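The last few percent of an electrophile on a second-order loss come slowly, and the bench habit for such a tail is the reciprocal rule known from step growth: the reciprocal of what remains climbs linearly with time.

the same everywhere: electrophile 0.049 M; free base 0.0539 M

|  | nucleophile | remark | time |
|---|---|---|---|
| north-east | 0.049 M (fed, over 20 h) | run made earlier |  |
| north-west | 0.11 M (fed, over 20 h) | run made earlier |  |
| flask | 0.0735 M (fed, over 20 h) |  | 10 d |

| run | time / d | electrophile / % | target / % |
|---|---|---|---|
| north-east | 0.625 | 27.4 | 1.8 |
| north-east | 2.08 | 8.7 | 4.7 |
| north-east | 4.00 | 3.9 | 6.4 |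
| north-east | 6.00 | 2.0 | 7.4 |
| north-east | 8.00 | 1.0 | 8.5 |
| north-west | 0.625 | 26.2 | 4.0 |
| north-west | 2.08 | 6.6 | 10.5 |
| north-west | 4.00 | 2.0 | 13.6 |
| north-west | 6.00 | 0.6 | 14.6 |
| north-west | 8.00 | 0.2 | 15.0 |

(scatter of a reading: 0.3 percentage points)

- part of the electrophile that has reacted at 10 d
- share of the unused nucleophile that is free and not bound as protonated nucleophile, at 10 d

- the earlier runs do not show how much of nucleophile is bound; that part of a forecast is a guess

Drawn through the north-east readings at 2.08 d and 4.00 d, the rule leaves 1.81% at 8.00 d, but the reading is lower, at 1.0%. The border shows in a ratio: target gained per electrophile lost between those readings is 35.4% in the north-east run and 67.4% in the north-west run. So the readings point to a path first order in electrophile, growing with nucleophile, beside the second-order loss.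

Taken at the logarithmic mean of the electrophile remaining, these ratios read as crossover levels of 3.28% in the north-east run and 7.96% in the north-west run. Pooled by nucleophile charge, they give 5.20% for the flask: the crossover level L, the remaining electrophile y at which both paths remove it equally.

Integrating the loss b·y·(1 + y/L) makes ln(1 + L/y) grow linearly at b, the pseudo-first-order constant. This b is the ratio times the logarithmic slope: 0.148 d⁻¹ and 0.419 d⁻¹, pooled to 0.262 d⁻¹ for the flask. Starting from 2.98%, interpolated at 4.00 d, this reckoning leaves 0.425% in the flask at 10 d. The binding of the nucleophile stays a guess.

The forecast gives 99.8% reacted and 92% free, holding that “most stays free”, while this reckoning gives 99.6% reacted.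

The flask gives 99.4% reacted, with 0.570% of the electrophile left, and >99.9% of the unused nucleophile free.

    crystals ⇌ acid set free, rate k1*(cs1 - [acid set free]) while solid is left; crystals form when [acid set free] > cs1 (solubility = 2.80 mM, k = 0.944 h⁻¹)
    nucleophile + acid set free ⇌ protonated nucleophile, settled at all times (K = 975 L mol⁻¹)
    2 electrophile → self-condensation product (k = 1.74 L mol⁻¹ h⁻¹)
    electrophile + nucleophile → acid set free + target (k = 0.144 L mol⁻¹ h⁻¹)
    acid set free + free base ⇌ salt of the base, settled at all times (K = 1.52 × 10⁶ L mol⁻¹)

In the flask the electrophile stood above the crossover level at 0.833 d, at 21.0%, and below it at 5.00 d, at 2.37%. Struck out of the flask, self-condensation takes the part reacted at 10 d from 99.4% to 78.9%, the largest single effect. For the neighbour with 0.12 M of nucleophile, the crossover level is 8.49%, and the same reckoning leaves 0.115%, while that flask holds 0.18%.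

Readings and results are calculated with constants of no real substance; noise was put on by code.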